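**Retrosynthetic overview**
- The target is traced back to the fully methylated flavone (tangeretin) by chelation-directed removal of the 5-O-methyl group and hydroxylation of C3.
- Ring A is fully substituted. Its fusion carbons C8a (bonded to O1) and C4a (bonded to the C4 carbonyl) are neighbours, and each has a methoxy-bearing carbon (C8, C5) on its outer side. This C8–C8a–C4a–C5 array maps onto a mirror-symmetric 3,4,5,6-tetramethoxybenzyne whose two aryne carbons take up oxygen and acyl carbon in one event.
- The flavone is therefore cut at C8a–O1, C4a–C4 and O1–C2 into the ortho-silylaryl triflate of that aryne and 3-(4-methoxyphenyl)propiolic acid.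
- The triflate comes from 1,2,3,4-tetramethoxybenzene by ortho-lithiation/borylation/oxidation to the phenol, ortho-bromination, then O-silylation, retro-Brook shift and triflation.
- Ring order: rings A and B are bought; ring C is the only ring formed, in the aryne step.

Key step: step 4

Assumption: the 5-O-methyl group is taken off last, because the C4 carbonyl chelate makes it the one methyl ether that BCl3 cleaves under mild conditions; the target has no stereocenter, so no stereocontrol is needed.

**Step 1**
Reactants: 1 1,2,3,4-tetramethoxybenzene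
Product: 4 2,3,4,5-tetramethoxyphenol, via aryllithium 2 (not isolated), via lithium aryltrimethoxyborate 3 (not isolated)
Conditions: n-BuLi, TMEDA, THF, 0 °C; B(OMe)3, −78 °C → rt; AcOH, 30% aq. H2O2, 0 °C → rt
Reagents that add atoms: hydrogen peroxide, OO
Why: Directed ortho-lithiation next to a methoxy group (the two free ring positions are equivalent), borate trapping and peroxide oxidation of the aryl–boron bond with 1,2-shift of carbon to oxygen form a standard arene-to-phenol sequence, and the acidic oxidation medium protects the electron-rich phenol from further oxidation.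

**Step 2**
Reactants: 4 2,3,4,5-tetramethoxyphenol
Product: 5 2-bromo-3,4,5,6-tetramethoxyphenol
Conditions: NBS, dry MeCN, −20 → 0 °C, dark
Reagents that add atoms: N-bromosuccinimide, O=C1CCC(=O)N1Br
Why: Electrophilic aromatic bromination can only occur at the single remaining ring C–H, which is ortho to the hydroxyl group, and the dry solvent and low temperature should hold back oxidation of the phenol to a quinone.

**Step 3**
Reactants: 5 2-bromo-3,4,5,6-tetramethoxyphenol
Product: 8 3,4,5,6-tetramethoxy-2-(trimethylsilyl)phenyl trifluoromethanesulfonate, via aryl silyl ether 6 (not isolated), via lithium ortho-silylphenoxide 7 (not isolated)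
Conditions: HMDS, THF, 70 °C, then evaporate; n-BuLi, THF, −100 → −78 °C; Tf2O, −100 °C → rt
Reagents that add atoms: hexamethyldisilazane, C[Si](C)(C)N[Si](C)(C)C; trifluoromethanesulfonic anhydride, O=S(=O)(OS(=O)(=O)C(F)(F)F)C(F)(F)F
Why: O-silylation, bromine–lithium exchange and retro-Brook 1,3-shift of silicon from oxygen to the lithiated carbon give the ortho-silyl phenoxide, which is triflated in the same flask; this is the standard one-flask preparation of ortho-silylaryl triflates.

**Step 4**
Reactants: 8 3,4,5,6-tetramethoxy-2-(trimethylsilyl)phenyl trifluoromethanesulfonate; 9 3-(4-methoxyphenyl)propiolic acid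
Product: 12 5,6,7,8-tetramethoxy-2-(4-methoxyphenyl)-4H-chromen-4-one (tangeretin), via tetramethoxybenzyne 10 (not isolated), via cesium ynone phenoxide 11 (not isolated)
Conditions: 8 (1.5 equiv), CsF (4 equiv), THF, sealed tube, 125 °C
Reagents that add atoms: none
Why: Fluoride attacks silicon and triflate leaves to give the symmetric aryne 10; the cesium carboxylate of 9 adds to it (C8a–O1), and the aryl anion formed beside the ester attacks the acyl carbon through a four-membered benzoxetene alkoxide that opens to the ortho-acyl phenoxide 11 (C4a–C4). This is the known insertion of arynes into the C–O bond of carboxylic acids, which with arylpropiolic acids continues to flavones. Ring C then closes by 6-endo-dig oxa-Michael addition of the phenoxide to the anisyl-bearing alkyne carbon (O1–C2), and protonation at C3 gives the pyranone; no stereocenter is formed. The step needs a single orientation of oxygen and acyl on ring A, which the mirror-symmetric aryne with a methoxy group beside each aryne carbon guarantees, and it needs 6-endo rather than 5-exo closure (flavone, not aurone), which the aprotic medium and the Michael polarisation of the ynone should favour. The Z conformation of the aryl ester holds the alkyne away from the aryl anion, so acyl transfer should outrun attack on the alkyne, and the excess of 8 offsets loss of aryl anion by protonation.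

**Step 5**
Reactants: 12 5,6,7,8-tetramethoxy-2-(4-methoxyphenyl)-4H-chromen-4-one
Product: 15 3-hydroxy-5,6,7,8-tetramethoxy-2-(4-methoxyphenyl)-4H-chromen-4-one, via 3-lithioflavone 13 (not isolated), via lithium flavonyltrimethoxyborate 14 (not isolated)
Conditions: LiN(i-Pr)2 (LDA), THF, −78 °C; B(OMe)3, −78 → 0 °C; AcOH, 30% aq. H2O2, 0 °C → rt
Reagents that add atoms: hydrogen peroxide, OO
Why: C3–H next to the C4 carbonyl is the only acidic C–H (ring A carries none) and is removed by the hindered amide at −78 °C, and borate trapping followed by peroxide oxidation of the C–B bond is a known flavone-to-flavonol sequence.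

**Step 6**
Reactants: 15 3-hydroxy-5,6,7,8-tetramethoxy-2-(4-methoxyphenyl)-4H-chromen-4-one
Product: 16 3,5-dihydroxy-6,7,8-trimethoxy-2-(4-methoxyphenyl)-4H-chromen-4-one (3,5-dihydroxy-6,7,8,4'-tetramethoxyflavone)
Conditions: BCl3 (3 equiv), CH2Cl2, −78 → 0 °C; then H2O
Reagents that add atoms: none
Why: Chelation-directed Lewis-acid ether cleavage: boron bridges the C4 carbonyl and the peri 5-methoxy oxygen in a six-membered chelate, so chloride removes only that methyl group, while the excess reagent covers the boron taken up by the 3-hydroxyl and the other four aryl methyl ethers lack this activation at 0 °C.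

**Compound list**
1 | 1,2,3,4-tetramethoxybenzene | COc1ccc(OC)c(OC)c1OC | starting material
2 | (2,3,4,5-tetramethoxyphenyl)lithium | [Li]c1cc(OC)c(OC)c(OC)c1OC | intermediate
3 | lithium trimethoxy(2,3,4,5-tetramethoxyphenyl)borate | [Li+].CO[B-](OC)(OC)c1cc(OC)c(OC)c(OC)c1OC | intermediate
4 | 2,3,4,5-tetramethoxyphenol | COc1cc(O)c(OC)c(OC)c1OC | intermediate
5 | 2-bromo-3,4,5,6-tetramethoxyphenol | COc1c(O)c(Br)c(OC)c(OC)c1OC | intermediate
6 | (2-bromo-3,4,5,6-tetramethoxyphenoxy)trimethylsilane | COc1c(O[Si](C)(C)C)c(Br)c(OC)c(OC)c1OC | intermediate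
7 | lithium 2,3,4,5-tetramethoxy-6-(trimethylsilyl)phenolate | [Li+].COc1c([O-])c([Si](C)(C)C)c(OC)c(OC)c1OC | intermediate
8 | 3,4,5,6-tetramethoxy-2-(trimethylsilyl)phenyl trifluoromethanesulfonate | COc1c(OC)c(OC)c(OS(=O)(=O)C(F)(F)F)c([Si](C)(C)C)c1OC | intermediate
9 | 3-(4-methoxyphenyl)propiolic acid | COc1ccc(C#CC(=O)O)cc1 | starting material
10 | 3,4,5,6-tetramethoxybenzyne | COC1=C(OC)C(OC)=C(OC)C#C1 | intermediate
11 | cesium 3,4,5,6-tetramethoxy-2-[3-(4-methoxyphenyl)prop-2-ynoyl]phenolate | [Cs+].COc1ccc(C#CC(=O)c2c([O-])c(OC)c(OC)c(OC)c2OC)cc1 | intermediate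
12 | 5,6,7,8-tetramethoxy-2-(4-methoxyphenyl)-4H-chromen-4-one (tangeretin) | COc1ccc(-c2cc(=O)c3c(OC)c(OC)c(OC)c(OC)c3o2)cc1 | intermediate
13 | [5,6,7,8-tetramethoxy-2-(4-methoxyphenyl)-4-oxo-4H-chromen-3-yl]lithium | COc1ccc(-c2oc3c(OC)c(OC)c(OC)c(OC)c3c(=O)c2[Li])cc1 | intermediate
14 | lithium trimethoxy[5,6,7,8-tetramethoxy-2-(4-methoxyphenyl)-4-oxo-4H-chromen-3-yl]borate | [Li+].COc1ccc(-c2oc3c(OC)c(OC)c(OC)c(OC)c3c(=O)c2[B-](OC)(OC)OC)cc1 | intermediate
15 | 3-hydroxy-5,6,7,8-tetramethoxy-2-(4-methoxyphenyl)-4H-chromen-4-one | COc1ccc(-c2oc3c(OC)c(OC)c(OC)c(OC)c3c(=O)c2O)cc1 | intermediate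
16 | 3,5-dihydroxy-6,7,8-trimethoxy-2-(4-methoxyphenyl)-4H-chromen-4-one | COc1ccc(-c2oc3c(OC)c(OC)c(OC)c(O)c3c(=O)c2O)cc1 | target

**Step count**
Total steps: 6. Longest linear sequence: 6 steps (1 → 4 → 5 → 8 → 12 → 15 → 16); acid 9 is bought and enters at step 4.

**Steps most likely to fail**

Step 4 (key step). The cesium arylpropiolate may decarboxylate at 125 °C before it meets the aryne. The aryl anion may also be protonated ahead of acyl transfer, which would stop the sequence at the aryl propiolate ester. Slow fluoride release from the doubly ortho-substituted silane would make both worse. The fallback uses known chemistry, sets out from 4 and comes back at 12. Phenol 4 is C-acetylated at its one free ring position with Ac2O and BF3·OEt2 (Friedel–Crafts acylation with in situ Fries shift) to give 1-(2-hydroxy-3,4,5,6-tetramethoxyphenyl)ethan-1-one F1. Claisen–Schmidt condensation with 4-methoxybenzaldehyde (KOH, EtOH, rt) should give (E)-1-(2-hydroxy-3,4,5,6-tetramethoxyphenyl)-3-(4-methoxyphenyl)prop-2-en-1-one F2. Catalytic I2 in DMSO at 130 °C then closes and dehydrogenates the chalcone to flavone 12.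

Step 5. The amide base may add at C2, or the 3-lithio species may open by β-elimination to the ynone phenoxide before the borate quench, so that the pyranone ring is lost instead of hydroxylated. The fallback sets out from 12 and comes back at 15. Dimethyldioxirane in acetone/CH2Cl2 at 0 °C epoxidises the C2–C3 double bond to the racemic, cis-fused 2,3-epoxy-5,6,7,8-tetramethoxy-2-(4-methoxyphenyl)chroman-4-one F3. Catalytic TsOH in CH2Cl2 then opens the epoxide at C2, and loss of the C3 proton should give flavonol 15.

Step 6. Site selectivity may be lost: boron is tied up by the 3-hydroxy/4-carbonyl chelate, cleavage of the 5-O-methyl group slows, and forcing the reaction begins to cleave the neighbouring 6-O-methyl group as well. The fallback sets out from 15 and comes back at 16. The 3-hydroxyl is masked with Ac2O in pyridine as 5,6,7,8-tetramethoxy-2-(4-methoxyphenyl)-4-oxo-4H-chromen-3-yl acetate F4, so that only the 4-carbonyl/5-methoxy chelate can form. BCl3 in CH2Cl2 at −78 → 0 °C then gives 5-hydroxy-6,7,8-trimethoxy-2-(4-methoxyphenyl)-4-oxo-4H-chromen-3-yl acetate F5. Catalytic K2CO3 in MeOH at 0 °C removes the acetate to give 16.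

**Further compounds**
F1 | step 4 | 1-(2-hydroxy-3,4,5,6-tetramethoxyphenyl)ethan-1-one | CC(=O)c1c(O)c(OC)c(OC)c(OC)c1OC
F2 | step 4 | (E)-1-(2-hydroxy-3,4,5,6-tetramethoxyphenyl)-3-(4-methoxyphenyl)prop-2-en-1-one | COc1ccc(/C=C/C(=O)c2c(O)c(OC)c(OC)c(OC)c2OC)cc1
F3 | step 5 | 2,3-epoxy-5,6,7,8-tetramethoxy-2-(4-methoxyphenyl)chroman-4-one (racemic, cis-fused, one enantiomer drawn) | O=C1[C@@H]3O[C@]3(c4ccc(OC)cc4)Oc2c(OC)c(OC)c(OC)c(OC)c12
F4 | step 6 | 5,6,7,8-tetramethoxy-2-(4-methoxyphenyl)-4-oxo-4H-chromen-3-yl acetate | COc1ccc(-c2oc3c(OC)c(OC)c(OC)c(OC)c3c(=O)c2OC(C)=O)cc1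
F5 | step 6 | 5-hydroxy-6,7,8-trimethoxy-2-(4-methoxyphenyl)-4-oxo-4H-chromen-3-yl acetate | COc1ccc(-c2oc3c(OC)c(OC)c(OC)c(O)c3c(=O)c2OC(C)=O)cc1
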